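## Retrosynthetic overview

1. Units A–D are counted from the phenol end and C7, C8, C9 are the side-chain carbons of each unit; the plan rests on ring A, the only ring with a free phenol, whose hydroxyl is para to the benzylic carbon C7 of unit A, while the C9 hydroxyl of that unit sits three atoms from C7 with the C8 aryl ether centre between them.
2. Last disconnection: the C7–O bond of unit A. The 7-deoxy tetramer is oxidised at ring A to a para-quinone methide and oxygen is delivered from a phenylboronic hemiester on O9. Two 1,3,2-dioxaborinane rings close in that step, each from its own molecule of phenylboronic acid, and are removed in the last one.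
3. The two C8–O–C4 aryl ethers are each cut to a phenol and an α-triflyloxy ester (SN2, inversion). Unit A comes from methyl (S)-glycidate and an aryl Grignard reagent. Unit B comes from methyl (R)-glycerate, then Weinreb ketone synthesis and chelate-controlled reduction to the erythro alcohol.
4. The trans-dihydrobenzofuran of units C and D is cut at C2–C3 (enantioselective rhodium carbenoid C–H insertion, then epimerisation at C3). The enal is carried as an aryl dioxolane and freed by Wittig olefination after the last hydride step.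
5. Order of ring formation: dihydrobenzofuran (step 8), then the two temporary dioxaborinanes on units A and B (step 27).

Key step: step 27

Assumption: dirhodium tetrakis[N-phthaloyl-(S)-tert-leucinate], Rh2(S-PTTL)4, is taken to give the (2R) dihydrobenzofuran in step 8; should it favour the (2S) series, the mirror-image catalyst Rh2(R-PTTL)4 is used and nothing else changes.

## Route

Step 1
Reactants: 1 syringaldehyde (4-hydroxy-3,5-dimethoxybenzaldehyde)
Product: 2 4-formyl-2,6-dimethoxyphenyl pivalate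
Conditions: PivCl, Et3N, DMAP (cat.), CH2Cl2, 0 °C to rt
Reagents that add atoms: pivaloyl chloride, CC(C)(C)C(=O)Cl
Why: Acylation of the phenol (esterification) masks the ring C oxygen as a hindered ester that should tolerate the basic and carbenoid steps ahead and is cleaved in the hydride reduction of step 9.

Step 2
Reactants: 2 4-formyl-2,6-dimethoxyphenyl pivalate
Product: 3 4-(hydroxymethyl)-2,6-dimethoxyphenyl pivalate
Conditions: NaBH4, THF–MeOH, 0 °C
Reagents that add atoms: none
Why: Borohydride reduction of the aldehyde is fast at 0 °C and should leave the hindered aryl pivalate untouched.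

Step 3
Reactants: 3 4-(hydroxymethyl)-2,6-dimethoxyphenyl pivalate
Product: 4 4-(bromomethyl)-2,6-dimethoxyphenyl pivalate
Conditions: PBr3, CH2Cl2, 0 °C
Reagents that add atoms: phosphorus tribromide, BrP(Br)Br
Why: Bromination of a benzylic alcohol with PBr3 is routine, and the acyloxy group keeps the benzyl bromide stable enough to handle.

Step 4
Reactants: 4 4-(bromomethyl)-2,6-dimethoxyphenyl pivalate; 5 5-iodovanillin (4-hydroxy-3-iodo-5-methoxybenzaldehyde)
Product: 6 4-[(4-formyl-2-iodo-6-methoxyphenoxy)methyl]-2,6-dimethoxyphenyl pivalate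
Conditions: K2CO3, DMF, rt
Reagents that add atoms: none
Why: Williamson ether synthesis of the acidic phenol with the benzylic bromide joins rings C and D through the OCH2 group whose C–H bond is inserted in step 8.

Step 5
Reactants: 6 the aldehyde of step 4
Product: 7 4-{[4-(1,3-dioxolan-2-yl)-2-iodo-6-methoxyphenoxy]methyl}-2,6-dimethoxyphenyl pivalate
Conditions: ethylene glycol, PPTS (cat.), benzene, reflux, Dean–Stark
Reagents that add atoms: ethylene glycol, OCCO
Why: Acetalisation under a mild pyridinium acid with removal of water protects the aldehyde against the zinc enolate, the carbenoid and the hydride and organometallic reagents, and should spare the benzylic aryl ether.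

Step 6
Reactants: 7 the aryl iodide of step 5
Product: 8 ethyl 2-[5-(1,3-dioxolan-2-yl)-2-{[3,5-dimethoxy-4-(pivaloyloxy)phenyl]methoxy}-3-methoxyphenyl]acetate
Conditions: BrZnCH2CO2Et, Pd2(dba)3 (2 mol%), XPhos (8 mol%), THF, 50 °C
Reagents that add atoms: (2-ethoxy-2-oxoethyl)zinc bromide, CCOC(=O)C[Zn]Br
Why: Palladium-catalysed cross-coupling of the aryl iodide with the Reformatsky reagent (Negishi-type α-arylation of an ester) installs the acetate arm ortho to the benzyl ether, and the zinc enolate is inert to the pivalate and the acetal.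

Step 7
Reactants: 8 the arylacetate of step 6
Product: 9 ethyl 2-diazo-2-[5-(1,3-dioxolan-2-yl)-2-{[3,5-dimethoxy-4-(pivaloyloxy)phenyl]methoxy}-3-methoxyphenyl]acetate
Conditions: p-ABSA, DBU, MeCN, 0 °C to rt
Reagents that add atoms: 4-acetamidobenzenesulfonyl azide, CC(=O)Nc1ccc(cc1)S(=O)(=O)N=[N+]=[N-]
Why: Regitz diazo transfer to the arylacetate gives the donor–acceptor diazo ester needed for carbenoid chemistry.

Step 8
Reactants: 9 the aryldiazoacetate of step 7
Product: 11 ethyl (2R,3R)-5-(1,3-dioxolan-2-yl)-2-[3,5-dimethoxy-4-(pivaloyloxy)phenyl]-7-methoxy-2,3-dihydro-1-benzofuran-3-carboxylate (trans), via cis ester 10 (not isolated)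
Conditions: Rh2(S-PTTL)4 (1 mol%), toluene, −60 °C; then DBU, 60 °C
Reagents that add atoms: none
Why: Enantioselective intramolecular 1,5 C–H insertion of the rhodium carbenoid into the benzylic ether CH2 closes the dihydrobenzofuran and sets C2 under control of the chiral carboxylate ligands, giving the cis ester, and DBU then epimerises the acidic C3 centre to the more stable trans ester without touching C2.

Step 9
Reactants: 11 the trans ester of step 8
Product: 12 4-[(2R,3S)-5-(1,3-dioxolan-2-yl)-3-(hydroxymethyl)-7-methoxy-2,3-dihydro-1-benzofuran-2-yl]-2,6-dimethoxyphenol (trans)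
Conditions: LiAlH4, THF, 0 °C to rt; Rochelle salt work-up
Reagents that add atoms: none
Why: Hydride reduction turns the ester into the C3 hydroxymethyl group and cleaves the aryl pivalate in the same operation, which frees the ring C phenol for the first etherification without touching a stereocentre.

Step 10
Reactants: 13 methyl (R)-2,2-dimethyl-1,3-dioxolane-4-carboxylate
Product: 14 methyl (R)-2,3-dihydroxypropanoate
Conditions: Dowex 50WX8 (H+ form), MeOH, rt
Reagents that add atoms: none
Why: Acid-catalysed transacetalisation in methanol removes the acetonide and leaves the methyl ester and the stereocentre unchanged.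

Step 11
Reactants: 14 methyl (R)-2,3-dihydroxypropanoate
Product: 15 methyl (R)-3-[(tert-butyldimethylsilyl)oxy]-2-hydroxypropanoate
Conditions: TBSCl (1.05 equiv), imidazole, CH2Cl2, 0 °C
Reagents that add atoms: tert-butyldimethylsilyl chloride, CC(C)(C)[Si](C)(C)Cl
Why: Silylation with one equivalent of silyl chloride is selective for the primary hydroxyl over the hindered and less nucleophilic α-hydroxy ester position.

Step 12
Reactants: 15 the silyl ether of step 11
Product: 16 methyl (R)-3-[(tert-butyldimethylsilyl)oxy]-2-[(trifluoromethanesulfonyl)oxy]propanoate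
Conditions: Tf2O, 2,6-lutidine, CH2Cl2, −78 °C; used crude
Reagents that add atoms: trifluoromethanesulfonic anhydride, O=S(=O)(OS(=O)(=O)C(F)(F)F)C(F)(F)F
Why: O-Sulfonylation of the secondary alcohol occurs with retention and gives an α-triflyloxy ester activated for SN2 displacement by the adjacent carbonyl group.

Step 13
Reactants: 12 the ring C phenol of step 9; 16 the triflate of step 12
Product: 17 methyl (S)-3-[(tert-butyldimethylsilyl)oxy]-2-{4-[(2R,3S)-5-(1,3-dioxolan-2-yl)-3-(hydroxymethyl)-7-methoxy-2,3-dihydro-1-benzofuran-2-yl]-2,6-dimethoxyphenoxy}propanoate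
Conditions: Cs2CO3, MeCN, 0 °C to rt
Reagents that add atoms: none
Why: SN2 displacement of the α-triflyloxy ester by the caesium phenoxide proceeds with inversion, turning the (R) triflate into the (S) aryl ether that is C8 of unit B, and under carbonate the phenoxide should outcompete the primary alcohol.

Step 14
Reactants: 17 the methyl ester of step 13
Product: 18 the N-methoxy-N-methylamide (Weinreb amide) of 17, (S) at C8
Conditions: MeNH(OMe)·HCl, iPrMgCl, THF, −20 °C
Reagents that add atoms: N,O-dimethylhydroxylamine hydrochloride, CNOC.Cl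
Why: Aminolysis of the methyl ester by the chloromagnesium amide gives the Weinreb amide at a temperature at which the α centre should not epimerise.

Step 15
Reactants: 19 4-bromo-2,6-dimethoxyphenol
Product: 20 (4-bromo-2,6-dimethoxyphenoxy)(tert-butyl)dimethylsilane
Conditions: TBSCl, imidazole, DMF, rt
Reagents that add atoms: tert-butyldimethylsilyl chloride, CC(C)(C)[Si](C)(C)Cl
Why: Silylation protects the phenol for halogen–lithium exchange, and an aryl silyl ether can later be removed without touching alkyl silyl ethers.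

Step 16
Reactants: 18 the Weinreb amide of step 14; 20 the aryl bromide of step 15
Product: 22 (S)-3-[(tert-butyldimethylsilyl)oxy]-1-{4-[(tert-butyldimethylsilyl)oxy]-3,5-dimethoxyphenyl}-2-{4-[(2R,3S)-5-(1,3-dioxolan-2-yl)-3-(hydroxymethyl)-7-methoxy-2,3-dihydro-1-benzofuran-2-yl]-2,6-dimethoxyphenoxy}propan-1-one, via aryllithium 21 (not isolated)
Conditions: 20 (2.2 equiv), n-BuLi, THF, −78 °C; then 18, −78 °C; aq. NH4Cl
Reagents that add atoms: none
Why: Bromine–lithium exchange gives the aryllithium, whose addition to the Weinreb amide stops at the chelated tetrahedral intermediate and releases the aryl ketone on work-up (Weinreb ketone synthesis), one equivalent being spent on the free hydroxyl.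

Step 17
Reactants: 22 the aryl ketone of step 16
Product: 23 (1R,2S)-3-[(tert-butyldimethylsilyl)oxy]-1-{4-[(tert-butyldimethylsilyl)oxy]-3,5-dimethoxyphenyl}-2-{4-[(2R,3S)-5-(1,3-dioxolan-2-yl)-3-(hydroxymethyl)-7-methoxy-2,3-dihydro-1-benzofuran-2-yl]-2,6-dimethoxyphenoxy}propan-1-ol (erythro)
Conditions: Zn(BH4)2, Et2O–THF, −20 °C
Reagents that add atoms: none
Why: Chelation-controlled reduction (Cram chelate model), in which zinc bridges the carbonyl and the α-aryloxy oxygen and hydride enters from the side of the C8 hydrogen, should give the anti (erythro) 7R alcohol, the bulky silyl ether at O9 not competing for the metal.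

Step 18
Reactants: 23 the erythro alcohol of step 17
Product: 24 4-[(1R,2S)-3-[(tert-butyldimethylsilyl)oxy]-2-{4-[(2R,3S)-5-(1,3-dioxolan-2-yl)-3-(hydroxymethyl)-7-methoxy-2,3-dihydro-1-benzofuran-2-yl]-2,6-dimethoxyphenoxy}-1-hydroxypropyl]-2,6-dimethoxyphenol
Conditions: Cs2CO3 (0.5 equiv), DMF–H2O (10:1), rt
Reagents that add atoms: none
Why: Carbonate-mediated hydrolysis cleaves the aryl silyl ether selectively, a phenoxide being a far better leaving group from silicon than an alkoxide, and should leave the primary silyl ether in place.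

Step 19
Reactants: 25 4-bromo-2-methoxyphenol
Product: 26 (4-bromo-2-methoxyphenoxy)tri(propan-2-yl)silane
Conditions: TIPSCl, imidazole, DMF, rt
Reagents that add atoms: triisopropylsilyl chloride, CC(C)[Si](Cl)(C(C)C)C(C)C
Why: Silylation with the bulky triisopropylsilyl group gives a phenol ether that should survive Grignard formation, carbonate and hydride and is removed by fluoride at the end.

Step 20
Reactants: 26 the aryl bromide of step 19; 27 methyl (S)-glycidate (methyl (S)-oxirane-2-carboxylate)
Product: 29 methyl (S)-2-hydroxy-3-{3-methoxy-4-[(triisopropylsilyl)oxy]phenyl}propanoate, via arylmagnesium bromide 28 (not isolated)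
Conditions: Mg, THF, rt; then CuI (10 mol%), 27, THF, −40 °C to −20 °C
Reagents that add atoms: none
Why: Copper-catalysed ring opening of the epoxide by the aryl Grignard reagent occurs at the unsubstituted C3, so the stereocentre is carried over unchanged and the (S) aryl lactate results.

Step 21
Reactants: 29 the aryl lactate of step 20
Product: 30 methyl (S)-3-{3-methoxy-4-[(triisopropylsilyl)oxy]phenyl}-2-[(trifluoromethanesulfonyl)oxy]propanoate
Conditions: Tf2O, 2,6-lutidine, CH2Cl2, −78 °C; used crude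
Reagents that add atoms: trifluoromethanesulfonic anhydride, O=S(=O)(OS(=O)(=O)C(F)(F)F)C(F)(F)F
Why: O-Sulfonylation with retention at low temperature gives the activated α-triflyloxy ester before elimination to the cinnamate can set in.

Step 22
Reactants: 24 the ring B phenol of step 18; 30 the triflate of step 21
Product: 31 methyl (R)-3-{3-methoxy-4-[(triisopropylsilyl)oxy]phenyl}-2-(aryloxy)propanoate, the aryloxy group being 24 bound through its ring B phenol oxygen
Conditions: K2CO3, MeCN, 0 °C to rt
Reagents that add atoms: none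
Why: A second SN2 etherification with inversion lets the potassium phenoxide of ring B displace the (S) triflate to give the (R) aryl ether that is C8 of unit A, while the secondary benzylic and primary hydroxyls stay unreactive under carbonate.

Step 23
Reactants: 31 the methyl ester of step 22
Product: 32 the (R)-primary alcohol from 31 (unit A: ArCH2–CH(OAr)–CH2OH; acetal and both silyl ethers retained)
Conditions: LiBH4, THF, 0 °C to rt
Reagents that add atoms: none
Why: Borohydride reduction of the α-aryloxy ester gives the primary alcohol and is inert to the acetal, the silyl ethers and the aryl ethers, and as the last hydride step it clears the way for the enal.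

Step 24
Reactants: 32 the acetal of step 23
Product: 33 the ring D aldehyde from 32 (dioxolane replaced by CHO)
Conditions: PPTS (cat.), acetone–H2O (10:1), 40 °C
Reagents that add atoms: water, O
Why: Mild acid-catalysed hydrolysis of the electron-rich aryl dioxolane frees the aldehyde under conditions too weak to ionise the benzylic alcohol of unit B.

Step 25
Reactants: 33 the aldehyde of step 24
Product: 34 the (E)-enal from 33 (ring D bears (E)-CH=CH–CHO)
Conditions: Ph3P=CHCHO (1.2 equiv), toluene, 80 °C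
Reagents that add atoms: (triphenylphosphoranylidene)acetaldehyde, O=CC=P(c1ccccc1)(c1ccccc1)c1ccccc1
Why: Wittig olefination with the stabilised formylmethylene ylide should give the (E)-enal, free hydroxyls being tolerated and a small excess limiting a second homologation.

Step 26
Reactants: 34 the silyl-protected enal of step 25
Product: 35 the 7-deoxy tetramer (target lacking the benzylic hydroxyl of unit A; unit A C8 is R)
Conditions: TBAF, AcOH, THF, 0 °C to rt
Reagents that add atoms: none
Why: Buffered fluoride desilylation removes the aryl triisopropylsilyl ether and the primary tert-butyldimethylsilyl ether without base-induced damage to the enal.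

Step 27
Reactants: 35 the 7-deoxy tetramer; 36 phenylboronic acid
Product: 39 the bis(phenylboronate) of the target (a 2-phenyl-1,3,2-dioxaborinane across O7/O9 of unit A and of unit B), via boronate hemiester 37 (not isolated), via quinone methide 38 (not isolated)
Conditions: PhB(OH)2 (3 equiv), 4 Å MS, CH2Cl2, rt; then DABCO (0.3 equiv), Ag2O (2 equiv), rt, dark
Reagents that add atoms: phenylboronic acid (second equivalent beside reactant 36), OB(O)c1ccccc1
Why: Proposed new method: two molecules of phenylboronic acid are built in, one closing a dioxaborinane by condensation with the 1,3-diol of unit B and the other esterifying O9 of unit A as a hemiester, before Ag2O removes two electrons and the C7 hydrogen from ring A, the only free phenol, to form the para-quinone methide; the amine-activated B–OH oxygen of the hemiester then adds to C7 in a 1,6-addition that restores the aromatic ring A and supplies the new benzylic oxygen. The closest known reaction types are the intramolecular oxa-conjugate addition of boronic acid hemiesters to hydroxy enones and the 1,6-addition of oxygen nucleophiles to para-quinone methides. The unit A dioxaborinane closes in a 6-exo-trig mode at the exocyclic C7=C1 bond, and the unit B dioxaborinane closes by condensation of the 1,3-diol with the boronic acid. The new C7 centre is set by the existing C8 centre: in the chair transition state the C8 aryloxy group and the quinone methide ring both lie equatorial, which gives the trans 4-aryl-5-aryloxy ring, that is the (7R,8S) erythro diol, and the reversible ionisation of a benzylic C–O bond para to a phenol should let any cis ring drain to the trans one. The step needs oxidation at ring A alone, secured by the single free phenol and by the boronate that masks the benzylic carbinol of unit B, and it needs oxygen delivery faster than tautomerisation of the quinone methide to the enol ether, which the tether should secure.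

Step 28
Reactants: 39 the bis(phenylboronate) of step 27
Product: 40 the target, (E)-3-[(2R,3S)-2-{4-[(1R,2S)-1,3-dihydroxy-1-{4-[(1R,2S)-1,3-dihydroxy-1-(4-hydroxy-3-methoxyphenyl)propan-2-yloxy]-3,5-dimethoxyphenyl}propan-2-yloxy]-3,5-dimethoxyphenyl}-3-(hydroxymethyl)-7-methoxy-2,3-dihydro-1-benzofuran-5-yl]prop-2-enal
Conditions: pinacol (6 equiv), THF–MeOH, rt
Reagents that add atoms: none
Why: Transesterification to the more stable five-membered pinacol boronate releases both 1,3-diols under neutral conditions that should not disturb the benzylic centres or the enal.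

## Compound list

1 | syringaldehyde (4-hydroxy-3,5-dimethoxybenzaldehyde) | COc1cc(C=O)cc(OC)c1O | starting material
2 | 4-formyl-2,6-dimethoxyphenyl pivalate | COc1cc(C=O)cc(OC)c1OC(=O)C(C)(C)C | intermediate
3 | 4-(hydroxymethyl)-2,6-dimethoxyphenyl pivalate | COc1cc(CO)cc(OC)c1OC(=O)C(C)(C)C | intermediate
4 | 4-(bromomethyl)-2,6-dimethoxyphenyl pivalate | COc1cc(CBr)cc(OC)c1OC(=O)C(C)(C)C | intermediate
5 | 5-iodovanillin (4-hydroxy-3-iodo-5-methoxybenzaldehyde) | COc1cc(C=O)cc(I)c1O | starting material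
6 | 4-[(4-formyl-2-iodo-6-methoxyphenoxy)methyl]-2,6-dimethoxyphenyl pivalate | COc1cc(C=O)cc(I)c1OCc1cc(OC)c(OC(=O)C(C)(C)C)c(OC)c1 | intermediate
7 | 4-{[4-(1,3-dioxolan-2-yl)-2-iodo-6-methoxyphenoxy]methyl}-2,6-dimethoxyphenyl pivalate | COc1cc(C2OCCO2)cc(I)c1OCc1cc(OC)c(OC(=O)C(C)(C)C)c(OC)c1 | intermediate
8 | ethyl 2-[5-(1,3-dioxolan-2-yl)-2-{[3,5-dimethoxy-4-(pivaloyloxy)phenyl]methoxy}-3-methoxyphenyl]acetate | CCOC(=O)Cc1cc(C2OCCO2)cc(OC)c1OCc1cc(OC)c(OC(=O)C(C)(C)C)c(OC)c1 | intermediate
9 | ethyl 2-diazo-2-[5-(1,3-dioxolan-2-yl)-2-{[3,5-dimethoxy-4-(pivaloyloxy)phenyl]methoxy}-3-methoxyphenyl]acetate | CCOC(=O)C(=[N+]=[N-])c1cc(C2OCCO2)cc(OC)c1OCc1cc(OC)c(OC(=O)C(C)(C)C)c(OC)c1 | intermediate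
10 | ethyl (2R,3S)-5-(1,3-dioxolan-2-yl)-2-[3,5-dimethoxy-4-(pivaloyloxy)phenyl]-7-methoxy-2,3-dihydro-1-benzofuran-3-carboxylate (cis; not isolated) | CC(C)(C)C(=O)Oc1c(OC)cc([C@@H]2Oc3c(OC)cc(C4OCCO4)cc3[C@@H]2C(=O)OCC)cc1OC | intermediate
11 | ethyl (2R,3R)-5-(1,3-dioxolan-2-yl)-2-[3,5-dimethoxy-4-(pivaloyloxy)phenyl]-7-methoxy-2,3-dihydro-1-benzofuran-3-carboxylate (trans) | CC(C)(C)C(=O)Oc1c(OC)cc([C@@H]2Oc3c(OC)cc(C4OCCO4)cc3[C@H]2C(=O)OCC)cc1OC | intermediate
12 | 4-[(2R,3S)-5-(1,3-dioxolan-2-yl)-3-(hydroxymethyl)-7-methoxy-2,3-dihydro-1-benzofuran-2-yl]-2,6-dimethoxyphenol (trans) | Oc1c(OC)cc([C@@H]2Oc3c(OC)cc(C4OCCO4)cc3[C@H]2CO)cc1OC | intermediate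
13 | methyl (R)-2,2-dimethyl-1,3-dioxolane-4-carboxylate | COC(=O)[C@H]1COC(C)(C)O1 | starting material
14 | methyl (R)-2,3-dihydroxypropanoate | COC(=O)[C@@H](CO)O | intermediate
15 | methyl (R)-3-[(tert-butyldimethylsilyl)oxy]-2-hydroxypropanoate | COC(=O)[C@@H](CO[Si](C)(C)C(C)(C)C)O | intermediate
16 | methyl (R)-3-[(tert-butyldimethylsilyl)oxy]-2-[(trifluoromethanesulfonyl)oxy]propanoate | COC(=O)[C@@H](CO[Si](C)(C)C(C)(C)C)OS(=O)(=O)C(F)(F)F | intermediate
17 | methyl (S)-3-[(tert-butyldimethylsilyl)oxy]-2-{4-[(2R,3S)-5-(1,3-dioxolan-2-yl)-3-(hydroxymethyl)-7-methoxy-2,3-dihydro-1-benzofuran-2-yl]-2,6-dimethoxyphenoxy}propanoate | COC(=O)[C@H](CO[Si](C)(C)C(C)(C)C)Oc1c(OC)cc([C@@H]2Oc3c(OC)cc(C4OCCO4)cc3[C@H]2CO)cc1OC | intermediate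
18 | (S)-3-[(tert-butyldimethylsilyl)oxy]-2-{4-[(2R,3S)-5-(1,3-dioxolan-2-yl)-3-(hydroxymethyl)-7-methoxy-2,3-dihydro-1-benzofuran-2-yl]-2,6-dimethoxyphenoxy}-N-methoxy-N-methylpropanamide | CON(C)C(=O)[C@H](CO[Si](C)(C)C(C)(C)C)Oc1c(OC)cc([C@@H]2Oc3c(OC)cc(C4OCCO4)cc3[C@H]2CO)cc1OC | intermediate
19 | 4-bromo-2,6-dimethoxyphenol | COc1cc(Br)cc(OC)c1O | starting material
20 | (4-bromo-2,6-dimethoxyphenoxy)(tert-butyl)dimethylsilane | COc1cc(Br)cc(OC)c1O[Si](C)(C)C(C)(C)C | intermediate
21 | {4-[(tert-butyldimethylsilyl)oxy]-3,5-dimethoxyphenyl}lithium (not isolated) | [Li]c1cc(OC)c(O[Si](C)(C)C(C)(C)C)c(OC)c1 | intermediate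
22 | (S)-3-[(tert-butyldimethylsilyl)oxy]-1-{4-[(tert-butyldimethylsilyl)oxy]-3,5-dimethoxyphenyl}-2-{4-[(2R,3S)-5-(1,3-dioxolan-2-yl)-3-(hydroxymethyl)-7-methoxy-2,3-dihydro-1-benzofuran-2-yl]-2,6-dimethoxyphenoxy}propan-1-one | CC(C)(C)[Si](C)(C)Oc1c(OC)cc(C(=O)[C@H](CO[Si](C)(C)C(C)(C)C)Oc2c(OC)cc([C@@H]3Oc4c(OC)cc(C5OCCO5)cc4[C@H]3CO)cc2OC)cc1OC | intermediate
23 | (1R,2S)-3-[(tert-butyldimethylsilyl)oxy]-1-{4-[(tert-butyldimethylsilyl)oxy]-3,5-dimethoxyphenyl}-2-{4-[(2R,3S)-5-(1,3-dioxolan-2-yl)-3-(hydroxymethyl)-7-methoxy-2,3-dihydro-1-benzofuran-2-yl]-2,6-dimethoxyphenoxy}propan-1-ol (erythro) | CC(C)(C)[Si](C)(C)Oc1c(OC)cc([C@@H](O)[C@H](CO[Si](C)(C)C(C)(C)C)Oc2c(OC)cc([C@@H]3Oc4c(OC)cc(C5OCCO5)cc4[C@H]3CO)cc2OC)cc1OC | intermediate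
24 | 4-[(1R,2S)-3-[(tert-butyldimethylsilyl)oxy]-2-{4-[(2R,3S)-5-(1,3-dioxolan-2-yl)-3-(hydroxymethyl)-7-methoxy-2,3-dihydro-1-benzofuran-2-yl]-2,6-dimethoxyphenoxy}-1-hydroxypropyl]-2,6-dimethoxyphenol | Oc1c(OC)cc([C@@H](O)[C@H](CO[Si](C)(C)C(C)(C)C)Oc2c(OC)cc([C@@H]3Oc4c(OC)cc(C5OCCO5)cc4[C@H]3CO)cc2OC)cc1OC | intermediate
25 | 4-bromo-2-methoxyphenol | COc1cc(Br)ccc1O | starting material
26 | (4-bromo-2-methoxyphenoxy)tri(propan-2-yl)silane | COc1cc(Br)ccc1O[Si](C(C)C)(C(C)C)C(C)C | intermediate
27 | methyl (S)-glycidate (methyl (S)-oxirane-2-carboxylate) | COC(=O)[C@@H]1CO1 | starting material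
28 | {3-methoxy-4-[(triisopropylsilyl)oxy]phenyl}magnesium bromide (not isolated) | COc1cc([Mg]Br)ccc1O[Si](C(C)C)(C(C)C)C(C)C | intermediate
29 | methyl (S)-2-hydroxy-3-{3-methoxy-4-[(triisopropylsilyl)oxy]phenyl}propanoate | COC(=O)[C@H](Cc1ccc(O[Si](C(C)C)(C(C)C)C(C)C)c(OC)c1)O | intermediate
30 | methyl (S)-3-{3-methoxy-4-[(triisopropylsilyl)oxy]phenyl}-2-[(trifluoromethanesulfonyl)oxy]propanoate | COC(=O)[C@H](Cc1ccc(O[Si](C(C)C)(C(C)C)C(C)C)c(OC)c1)OS(=O)(=O)C(F)(F)F | intermediate
31 | protected tetramer ester: 24 etherified at its ring B phenol oxygen with the (R)-1-methoxy-1-oxo-3-{3-methoxy-4-[(triisopropylsilyl)oxy]phenyl}propan-2-yl group; unit B (7R,8S), dihydrobenzofuran (2R,3S) | COc1cc(C[C@H](C(=O)OC)Oc2c(OC)cc([C@@H](O)[C@H](CO[Si](C)(C)C(C)(C)C)Oc3c(OC)cc([C@@H]4Oc5c(OC)cc(C6OCCO6)cc5[C@H]4CO)cc3OC)cc2OC)ccc1O[Si](C(C)C)(C(C)C)C(C)C | intermediate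
32 | protected 7-deoxy tetramer alcohol: as 31 with CH2OH in place of CO2Me, unit A C8 (R) | COc1cc(C[C@H](CO)Oc2c(OC)cc([C@@H](O)[C@H](CO[Si](C)(C)C(C)(C)C)Oc3c(OC)cc([C@@H]4Oc5c(OC)cc(C6OCCO6)cc5[C@H]4CO)cc3OC)cc2OC)ccc1O[Si](C(C)C)(C(C)C)C(C)C | intermediate
33 | ring D aldehyde: as 32 with CHO in place of the 1,3-dioxolan-2-yl group | COc1cc(C[C@H](CO)Oc2c(OC)cc([C@@H](O)[C@H](CO[Si](C)(C)C(C)(C)C)Oc3c(OC)cc([C@@H]4Oc5c(OC)cc(C=O)cc5[C@H]4CO)cc3OC)cc2OC)ccc1O[Si](C(C)C)(C(C)C)C(C)C | intermediate
34 | silyl-protected 7-deoxy enal: as 33 with (E)-CH=CH–CHO on ring D | COc1cc(C[C@H](CO)Oc2c(OC)cc([C@@H](O)[C@H](CO[Si](C)(C)C(C)(C)C)Oc3c(OC)cc([C@@H]4Oc5c(OC)cc(/C=C/C=O)cc5[C@H]4CO)cc3OC)cc2OC)ccc1O[Si](C(C)C)(C(C)C)C(C)C | intermediate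
35 | 7-deoxy tetramer: the target without the benzylic hydroxyl of unit A; unit A C8 (R), unit B (7R,8S), dihydrobenzofuran (2R,3S), (E)-enal | COc1cc(C[C@H](CO)Oc2c(OC)cc([C@@H](O)[C@H](CO)Oc3c(OC)cc([C@@H]4Oc5c(OC)cc(/C=C/C=O)cc5[C@H]4CO)cc3OC)cc2OC)ccc1O | intermediate
36 | phenylboronic acid | OB(O)c1ccccc1 | starting material
37 | boronate hemiester of 35: phenylboronic hemiester on O9 of unit A and 2-phenyl-1,3,2-dioxaborinane across O7/O9 of unit B (drawn without the reversible hemiester at the unit C hydroxymethyl; not isolated) | COc1cc(C[C@H](COB(O)c2ccccc2)Oc2c(OC)cc([C@H]3OB(c4ccccc4)OC[C@@H]3Oc3c(OC)cc([C@@H]4Oc5c(OC)cc(/C=C/C=O)cc5[C@H]4CO)cc3OC)cc2OC)ccc1O | intermediate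
38 | ring A para-quinone methide of 37 (4-alkylidene-2-methoxycyclohexa-2,5-dien-1-one with exocyclic C7=C1; not isolated) | COC1=CC(=C[C@H](COB(O)c2ccccc2)Oc2c(OC)cc([C@H]3OB(c4ccccc4)OC[C@@H]3Oc3c(OC)cc([C@@H]4Oc5c(OC)cc(/C=C/C=O)cc5[C@H]4CO)cc3OC)cc2OC)C=CC1=O | intermediate
39 | bis(phenylboronate) of the target: trans-2-phenyl-1,3,2-dioxaborinanes across O7/O9 of unit A and of unit B, each (7R,8S) | COc1cc([C@H]2OB(c3ccccc3)OC[C@@H]2Oc2c(OC)cc([C@H]3OB(c4ccccc4)OC[C@@H]3Oc3c(OC)cc([C@@H]4Oc5c(OC)cc(/C=C/C=O)cc5[C@H]4CO)cc3OC)cc2OC)ccc1O | intermediate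
40 | CNP0192639.1, (E)-3-[(2R,3S)-2-{4-[(1R,2S)-1,3-dihydroxy-1-{4-[(1R,2S)-1,3-dihydroxy-1-(4-hydroxy-3-methoxyphenyl)propan-2-yloxy]-3,5-dimethoxyphenyl}propan-2-yloxy]-3,5-dimethoxyphenyl}-3-(hydroxymethyl)-7-methoxy-2,3-dihydro-1-benzofuran-5-yl]prop-2-enal | COc1cc([C@@H](O)[C@H](CO)Oc2c(OC)cc([C@@H](O)[C@H](CO)Oc3c(OC)cc([C@@H]4Oc5c(OC)cc(/C=C/C=O)cc5[C@H]4CO)cc3OC)cc2OC)ccc1O | target

## Step count and risks

Total step count: 28. Longest linear sequence: 21 steps (steps 1–9, 13, 14, 16–18 and 22–28, from syringaldehyde).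

Steps most likely to fail:

1. Step 27 (the one new method). The quinone methide may tautomerise under the amine to the aryl enol ether, the ring A phenoxyl radical may couple before the second electron is removed, or untethered water or boronic acid may add without facial control; each would have to be slower than delivery of the boron-bound oxygen. The fallback uses known chemistry only and builds the benzylic carbinol of unit A the way that of unit B is built. It sets out from phenol 24 and comes back to the route at target 40, so that 35 to 39 are not passed. Phenol 24 is alkylated with triflate 16 (Cs2CO3, MeCN, inversion) to give the unit A methyl ester F1. Aminolysis with MeNH(OMe)·HCl and iPrMgCl gives the Weinreb amide F2. The ring A aryllithium F3, made from bromide 26 and n-BuLi at −78 °C, is added to give the aryl ketone F4. Zn(BH4)2 reduces it under chelate control to the erythro alcohol F5. PPTS in wet acetone frees the aldehyde F6, Ph3P=CHCHO gives the enal F7, and TBAF with AcOH removes the two tert-butyldimethylsilyl ethers and the triisopropylsilyl ether to give 40.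

2. Step 8. The carbenoid may discriminate poorly between the two enantiotopic benzylic hydrogens, or in the opposite sense, and reversible opening of the furan ring during the DBU epimerisation would erode the configuration at C2. The fallback gives up catalyst control for resolution. It sets out from diazo ester 9 and comes back at trans ester 11. Insertion with the achiral catalyst Rh2(OAc)4 (CH2Cl2, rt) gives cis ester 10 together with the enantiomeric cis ester F8. DBU converts the pair into 11 and the enantiomeric trans ester F9. The two are parted by preparative chromatography on a chiral stationary phase (amylose tris(3,5-dimethylphenylcarbamate)), and 11 goes on to step 9.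

3. Step 17. Hydride delivery through an open, Felkin–Anh-type transition state may compete with the zinc chelate and raise the share of the threo alcohol. The fallback replaces substrate control by catalyst control. It sets out from ketone 22 and comes back at alcohol 23. A Corey–Bakshi–Shibata reduction with the (R)-configured B-methyl oxazaborolidine and BH3·SMe2 (toluene, −30 °C) is used; with the aryl group as the large substituent it should deliver the (7R) carbinol whatever the chelate preference. This fallback makes no compound outside the list (F0).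

Further compounds
F1 | step 27 | unit A methyl ester: 24 etherified at its ring B phenol oxygen with the (S)-3-[(tert-butyldimethylsilyl)oxy]-1-methoxy-1-oxopropan-2-yl group | COC(=O)[C@H](CO[Si](C)(C)C(C)(C)C)Oc1c(OC)cc([C@@H](O)[C@H](CO[Si](C)(C)C(C)(C)C)Oc2c(OC)cc([C@@H]3Oc4c(OC)cc(C5OCCO5)cc4[C@H]3CO)cc2OC)cc1OC
F2 | step 27 | Weinreb amide: the N-methoxy-N-methylamide of F1, (S) at unit A C8 | CON(C)C(=O)[C@H](CO[Si](C)(C)C(C)(C)C)Oc1c(OC)cc([C@@H](O)[C@H](CO[Si](C)(C)C(C)(C)C)Oc2c(OC)cc([C@@H]3Oc4c(OC)cc(C5OCCO5)cc4[C@H]3CO)cc2OC)cc1OC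
F3 | step 27 | ring A aryllithium: {3-methoxy-4-[(triisopropylsilyl)oxy]phenyl}lithium | [Li]c1ccc(O[Si](C(C)C)(C(C)C)C(C)C)c(OC)c1
F4 | step 27 | aryl ketone: unit A 1-{3-methoxy-4-[(triisopropylsilyl)oxy]phenyl}propan-1-one, (S) at C8, O9 silylated, on the ring B oxygen of 24 | COc1cc(C(=O)[C@H](CO[Si](C)(C)C(C)(C)C)Oc2c(OC)cc([C@@H](O)[C@H](CO[Si](C)(C)C(C)(C)C)Oc3c(OC)cc([C@@H]4Oc5c(OC)cc(C6OCCO6)cc5[C@H]4CO)cc3OC)cc2OC)ccc1O[Si](C(C)C)(C(C)C)C(C)C
F5 | step 27 | erythro alcohol: F4 reduced to the unit A (7R,8S) carbinol | COc1cc([C@@H](O)[C@H](CO[Si](C)(C)C(C)(C)C)Oc2c(OC)cc([C@@H](O)[C@H](CO[Si](C)(C)C(C)(C)C)Oc3c(OC)cc([C@@H]4Oc5c(OC)cc(C6OCCO6)cc5[C@H]4CO)cc3OC)cc2OC)ccc1O[Si](C(C)C)(C(C)C)C(C)C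
F6 | step 27 | aldehyde: F5 with CHO in place of the 1,3-dioxolan-2-yl group | COc1cc([C@@H](O)[C@H](CO[Si](C)(C)C(C)(C)C)Oc2c(OC)cc([C@@H](O)[C@H](CO[Si](C)(C)C(C)(C)C)Oc3c(OC)cc([C@@H]4Oc5c(OC)cc(C=O)cc5[C@H]4CO)cc3OC)cc2OC)ccc1O[Si](C(C)C)(C(C)C)C(C)C
F7 | step 27 | enal: F6 with (E)-CH=CH–CHO on ring D, the tris-silyl ether of the target | COc1cc([C@@H](O)[C@H](CO[Si](C)(C)C(C)(C)C)Oc2c(OC)cc([C@@H](O)[C@H](CO[Si](C)(C)C(C)(C)C)Oc3c(OC)cc([C@@H]4Oc5c(OC)cc(/C=C/C=O)cc5[C@H]4CO)cc3OC)cc2OC)ccc1O[Si](C(C)C)(C(C)C)C(C)C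
F8 | step 8 | enantiomeric cis ester: ethyl (2S,3R)-5-(1,3-dioxolan-2-yl)-2-[3,5-dimethoxy-4-(pivaloyloxy)phenyl]-7-methoxy-2,3-dihydro-1-benzofuran-3-carboxylate | CC(C)(C)C(=O)Oc1c(OC)cc([C@H]2Oc3c(OC)cc(C4OCCO4)cc3[C@H]2C(=O)OCC)cc1OC
F9 | step 8 | enantiomeric trans ester: ethyl (2S,3S)-5-(1,3-dioxolan-2-yl)-2-[3,5-dimethoxy-4-(pivaloyloxy)phenyl]-7-methoxy-2,3-dihydro-1-benzofuran-3-carboxylate | CC(C)(C)C(=O)Oc1c(OC)cc([C@H]2Oc3c(OC)cc(C4OCCO4)cc3[C@@H]2C(=O)OCC)cc1OC
F0 | step 17 | none | none
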